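## Retrosynthetic overview
- The target comes from hispidulin by chemoselective bis-O-sulfation of 7-OH and 4'-OH. The chelated 5-OH stays free.
- Ring C is cut at three bonds at once (C4–C4a, C3–C4, O1–C2), giving an o-iodophenol, CO and an aryl acetylene. These are joined by a palladium carbonylative annulation, which replaces the usual chalcone or Baker–Venkataraman route and the semisynthesis from scutellarein.
- The iodophenol comes from a symmetrical phenol. That phenol is made by sterically controlled iridium C–H borylation/oxidation of bis-MOM 2-methoxyresorcinol, so the 6-OMe is differentiated from the start.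
- Rings A and B are bought as arenes. Ring C (the pyranone) is the only ring formed, in step 4.

Assumption: the target has no stereocentre or stereogenic axis, so there is no enantiomer to select. It is delivered as the free bis(hydrogen sulfate), exactly as drawn.

## Route

Step 1
Reactants: 1 2-methoxyresorcinol (2-methoxybenzene-1,3-diol)
Product: 2 2-methoxy-1,3-bis(methoxymethoxy)benzene
Conditions: NaH (2.5 equiv), MOMCl (2.5 equiv), DMF, 0 °C to rt
Reagents that add atoms: chloromethyl methyl ether (MOMCl), COCCl
Why: Williamson-type O-alkylation of the two equivalent phenoxides installs an acetal protecting group that has no arene C–H bonds to compete in step 2, survives amine, CO and palladium, and later leaves in mild acid without touching the aryl methyl ether; no stereocentre is formed.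

Step 2
Reactants: 2 2-methoxy-1,3-bis(methoxymethoxy)benzene
Product: 4 4-methoxy-3,5-bis(methoxymethoxy)phenol, via aryl pinacol boronate 3 (not isolated)
Conditions: [Ir(OMe)(cod)]2 (1.5 mol %), dtbpy (3 mol %), B2pin2 (1.0 equiv), THF, 80 °C (sealed), 16 h; evaporate; then 30% H2O2, aq NaOH, THF, 0 °C
Reagents that add atoms: hydrogen peroxide, OO; bis(pinacolato)diboron, CC1(C)OB(OC1(C)C)B1OC(C)(C)C(C)(C)O1 (its boron stays only in 3)
Why: Sterically governed iridium-catalysed aromatic C–H borylation (through a tris(boryl) complex of trivalent iridium) attacks only C5, the one ring C–H without an ortho substituent and a site that electrophilic substitution cannot reach, and one-pot boronate oxidation (1,2-aryl shift from boron to oxygen) turns C–B into C–OH; no stereocentre is formed.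

Step 3
Reactants: 4 4-methoxy-3,5-bis(methoxymethoxy)phenol
Product: 5 2-iodo-4-methoxy-3,5-bis(methoxymethoxy)phenol
Conditions: NIS (1.0 equiv), MeCN, −20 to 0 °C, dark
Reagents that add atoms: N-iodosuccinimide, O=C1CCC(=O)N1I
Why: In this electrophilic aromatic iodination ortho to the free phenol the only two ring C–H bonds are equivalent by symmetry, so one equivalent of NIS at low temperature can give only one mono-iodide, and the first iodine slows a second attack.

Step 4 (key step)
Reactants: 5 2-iodo-4-methoxy-3,5-bis(methoxymethoxy)phenol; 6 1-(benzyloxy)-4-ethynylbenzene (1.5 equiv)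
Product: 8 2-[4-(benzyloxy)phenyl]-6-methoxy-5,7-bis(methoxymethoxy)-4H-chromen-4-one, via o-hydroxyaryl ynone 7 (not isolated)
Conditions: PdCl2(dppf) (5 mol %), CO (20 bar), Et2NH, 120 °C, autoclave
Reagents that add atoms: carbon monoxide, [C-]#[O+]
Why: In this carbonylative Sonogashira coupling followed by 6-endo-dig oxa-Michael closure (carbonylative annulation of an o-iodophenol), zerovalent palladium inserts into the carbon–iodine bond, CO insertion gives the acyl complex of divalent palladium, the amine-activated alkyne is acylated to ynone 7, and diethylamine steers ring closure to the pyranone and not the aurone, so ring C with C4 from CO forms in one operation with no stereocentre.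

Step 5
Reactants: 8 2-[4-(benzyloxy)phenyl]-6-methoxy-5,7-bis(methoxymethoxy)-4H-chromen-4-one
Product: 10 hispidulin (5,7-dihydroxy-2-(4-hydroxyphenyl)-6-methoxy-4H-chromen-4-one), via debenzylated bis-MOM flavone 9 (not isolated)
Conditions: H2 (1 atm), Pd/C (10 wt %), THF–MeOH, rt; filter; then HCl (1.25 M in MeOH), 50 °C
Reagents that add atoms: none
Why: Catalytic hydrogenolysis of the benzyl aryl ether followed by acid-catalysed acetal exchange of both MOM groups with methanol frees all three phenols, under conditions in which the flavone C2–C3 double bond and the 6-OMe aryl methyl ether are inert.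

Step 6
Reactants: 10 hispidulin
Product: 12 hispidulin 7,4'-disulfate (5-hydroxy-6-methoxy-4-oxo-2-[4-(sulfooxy)phenyl]-4H-chromen-7-yl hydrogen sulfate), via bis(pyridinium) disulfate salt 11 (not isolated)
Conditions: SO3·pyridine (5 equiv), pyridine, 0 °C to rt; C18 desalting (H2O/MeOH); sulfonic acid cation-exchange resin (H+ form), H2O, 4 °C; freeze-dry
Reagents that add atoms: sulfur trioxide–pyridine complex, O=S(=O)([O-])[n+]1ccccc1
Why: Phenol O-sulfation with an amine–SO3 complex is chemoselective because the 5-OH is locked in a strong hydrogen bond to the C4 carbonyl and crowded by the 6-OMe, so only the acidic 7-OH and the 4'-OH react, and cold cation exchange replaces pyridinium by protons to give the free bis(hydrogen sulfate).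

## Compound list
1 | 2-methoxyresorcinol | COc1c(O)cccc1O | starting material
2 | 2-methoxy-1,3-bis(methoxymethoxy)benzene | COCOc1cccc(OCOC)c1OC | intermediate
3 | 2-[4-methoxy-3,5-bis(methoxymethoxy)phenyl]-4,4,5,5-tetramethyl-1,3,2-dioxaborolane | COCOc1cc(B2OC(C)(C)C(C)(C)O2)cc(OCOC)c1OC | intermediate
4 | 4-methoxy-3,5-bis(methoxymethoxy)phenol | COCOc1cc(O)cc(OCOC)c1OC | intermediate
5 | 2-iodo-4-methoxy-3,5-bis(methoxymethoxy)phenol | COCOc1cc(O)c(I)c(OCOC)c1OC | intermediate
6 | 1-(benzyloxy)-4-ethynylbenzene | C#Cc1ccc(OCc2ccccc2)cc1 | starting material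
7 | 3-[4-(benzyloxy)phenyl]-1-[2-hydroxy-5-methoxy-4,6-bis(methoxymethoxy)phenyl]prop-2-yn-1-one | COCOc1cc(O)c(C(=O)C#Cc2ccc(OCc3ccccc3)cc2)c(OCOC)c1OC | intermediate
8 | 2-[4-(benzyloxy)phenyl]-6-methoxy-5,7-bis(methoxymethoxy)-4H-chromen-4-one | COCOc1cc2oc(-c3ccc(OCc4ccccc4)cc3)cc(=O)c2c(OCOC)c1OC | intermediate
9 | 2-(4-hydroxyphenyl)-6-methoxy-5,7-bis(methoxymethoxy)-4H-chromen-4-one | COCOc1cc2oc(-c3ccc(O)cc3)cc(=O)c2c(OCOC)c1OC | intermediate
10 | hispidulin | COc1c(O)cc2oc(-c3ccc(O)cc3)cc(=O)c2c1O | intermediate
11 | bis(pyridinium) salt of hispidulin 7,4'-disulfate | COc1c(OS(=O)(=O)[O-])cc2oc(-c3ccc(OS(=O)(=O)[O-])cc3)cc(=O)c2c1O.c1cc[nH+]cc1.c1cc[nH+]cc1 | intermediate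
12 | hispidulin 7,4'-disulfate (achiral) | COc1c(OS(=O)(=O)O)cc2oc(-c3ccc(OS(=O)(=O)O)cc3)cc(=O)c2c1O | target

## Step count and risks
Total step count: 6.
Longest linear sequence: 6 steps (1 to 12). Compound 6 is bought.

**Step 4 (highest risk).**
- Failure mode: the iodide is electron-rich and flanked on both sides. Carbonylation may lose out to the diethylamide, to direct coupling that gives a benzofuran, or to the aurone.
- Fallback: the carbonyl carbon arrives already attached to the alkyne, so no CO gas is used. It sets out from 5 and 6.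
- Compound 6 is deprotonated with nBuLi (THF, −78 °C) and acylated with N-methoxy-N-methylcarbamoyl chloride. This gives the Weinreb amide 3-[4-(benzyloxy)phenyl]-N-methoxy-N-methylprop-2-ynamide F1.
- Compound 5 is deprotonated with MeMgCl and then undergoes iodine–magnesium exchange with iPrMgCl·LiCl (THF, −20 °C). This gives chloromagnesium 2-(chloromagnesio)-4-methoxy-3,5-bis(methoxymethoxy)phenoxide F2.
- F2 is acylated once by F1 (Weinreb ketone synthesis). After NH4Cl work-up this gives ynone 7, where the fallback comes back to the route.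
- Isolated 7 is closed to 8 with Et2NH in DMF at 60 °C.

**Step 2.**
- Failure mode: the trialkoxyarene may be borylated too slowly, or not cleanly at C5.
- Fallback: C5–H is made the most acidic site, so steric accessibility no longer matters. It sets out from 2.
- NBS (2.1 equiv, MeCN, 0 °C) brominates both activated positions. This gives 1,5-dibromo-3-methoxy-2,4-bis(methoxymethoxy)benzene F3.
- LDA (THF, −78 °C) removes the only remaining ring proton, which sits between the two bromines. Trapping with B(OMe)3 gives dimethyl [2,6-dibromo-4-methoxy-3,5-bis(methoxymethoxy)phenyl]boronate F4.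
- H2O2/NaOH in the same flask gives 2,6-dibromo-4-methoxy-3,5-bis(methoxymethoxy)phenol F5.
- Hydrodebromination (H2, Pd/C, NaOAc, MeOH) comes back to the route at 4.

**Step 6.**
- Failure mode: under- or over-sulfation gives ionic mixtures that are hard to separate. The free acid can also hydrolyse itself during isolation.
- Fallback: protected sulfate diesters are used, which are neutral and can be purified on silica. It sets out from 10.
- 2,2,2-Trichloroethyl chlorosulfate (2.4 equiv), Et3N and DMAP in THF at 0 °C give hispidulin 7,4'-bis(2,2,2-trichloroethyl sulfate) F6. It is purified away from any mono- or tri-ester.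
- Reductive fragmentation with Zn dust and HCO2NH4 in MeOH at rt gives the diammonium salt of hispidulin 7,4'-disulfate F7.
- Cold passage through the H+ resin comes back to the route at 12.

## Further compounds
F1 | step 4 | 3-[4-(benzyloxy)phenyl]-N-methoxy-N-methylprop-2-ynamide | CON(C)C(=O)C#Cc1ccc(OCc2ccccc2)cc1
F2 | step 4 | chloromagnesium 2-(chloromagnesio)-4-methoxy-3,5-bis(methoxymethoxy)phenoxide | COCOc1cc(O[Mg]Cl)c([Mg]Cl)c(OCOC)c1OC
F3 | step 2 | 1,5-dibromo-3-methoxy-2,4-bis(methoxymethoxy)benzene | COCOc1c(Br)cc(Br)c(OCOC)c1OC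
F4 | step 2 | dimethyl [2,6-dibromo-4-methoxy-3,5-bis(methoxymethoxy)phenyl]boronate | COCOc1c(Br)c(B(OC)OC)c(Br)c(OCOC)c1OC
F5 | step 2 | 2,6-dibromo-4-methoxy-3,5-bis(methoxymethoxy)phenol | COCOc1c(Br)c(O)c(Br)c(OCOC)c1OC
F6 | step 6 | hispidulin 7,4'-bis(2,2,2-trichloroethyl sulfate) | COc1c(OS(=O)(=O)OCC(Cl)(Cl)Cl)cc2oc(-c3ccc(OS(=O)(=O)OCC(Cl)(Cl)Cl)cc3)cc(=O)c2c1O
F7 | step 6 | diammonium salt of hispidulin 7,4'-disulfate | COc1c(OS(=O)(=O)[O-])cc2oc(-c3ccc(OS(=O)(=O)[O-])cc3)cc(=O)c2c1O.[NH4+].[NH4+]
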